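The ring is numbered C1 (bears C7H2OH), C2 (ketone), C3 (enoate ester), C4 (isopropyl, methine C8), C5 (propionate), C6 (vinylic CH). An oxygen on C5 beside a C4 that carries a branched three-carbon group marks a carbonyl-ene retron, so the ring is opened at C4–C5. In the forward sense an open-chain (Z)-4-oxo-enal, whose aldehyde is C5 and whose isobutenyl alkene C4=C8 sits next to the silylated C3 carbinol, cyclises under a Lewis acid. One operation closes the six-membered ring, forms C4–C5, sets C4 and C5 from C3 and leaves C8 as an isopropenyl group. The keto-enal is made by oxidative opening of a 2,3-disubstituted furan.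

Key step: step 6

Remark: the C3 oxygen of the cyclisation precursor carries a triethylsilyl group, which can be removed beside the primary TBDPS ether, and the C3 stereocentre is set by a face-selective organozinc addition, because a reduction of the furyl isobutenyl ketone would have to distinguish two sp2 flanks. Furan C2 becomes ring C2 and furan C5 becomes ring C5.

Step 1
Reactants: 1 3-furanmethanol
Product: 2 tert-butyl(furan-3-ylmethoxy)diphenylsilane
Conditions: TBDPSCl, imidazole, DMF, 0 °C → rt
Reagents that add atoms: tert-butyl(chloro)diphenylsilane, CC(C)(C)[Si](Cl)(c1ccccc1)c1ccccc1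
Why: Imidazole-promoted silylation of a primary alcohol; the TBDPS ether tolerates organolithium, Lewis acid and buffered fluoride and is kept until the last step.

Step 2
Reactants: 2 tert-butyl(furan-3-ylmethoxy)diphenylsilane
Product: 3 [(2-bromofuran-3-yl)methoxy](tert-butyl)diphenylsilane
Conditions: NBS (1.0 equiv), DMF, −20 → 0 °C, dark
Reagents that add atoms: N-bromosuccinimide, O=C1CCC(=O)N1Br
Why: Electrophilic bromination of a 3-alkylfuran takes the α-position flanked by the substituent (furan C2), as with 3-methylfuran, and one equivalent in dry DMF should avoid dibromination and ring opening.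

Step 3
Reactants: 3 [(2-bromofuran-3-yl)methoxy](tert-butyl)diphenylsilane, 4 3-methylbut-2-enal
Product: 7 (1R)-1-{3-[(tert-butyldiphenylsilyloxy)methyl]furan-2-yl}-3-methylbut-2-en-1-ol, via 2-lithiofuran 5 (not isolated), via ethyl(furyl)zinc 6 (not isolated)
Conditions: n-BuLi, t-BuOMe, −78 °C; EtZnCl; TEEDA; (−)-MIB (5 mol %), 4, toluene–hexanes, 0 °C; H2O
Reagents that add atoms: none
Why: Bromine–lithium exchange places the metal at furan C2, transmetalation gives a mixed ethyl(furyl)zinc that transfers only its sp2 group, and the zinc aminoalkoxide formed from (−)-MIB, (2S)-3-exo-morpholinoisoborneol, delivers that group to the Si face of the aldehyde (the sense established for amino-alcohol-catalysed organozinc additions), which makes the carbinol R; TEEDA (N,N,N′,N′-tetraethylethylenediamine) sequesters LiCl so that the racemic background addition is suppressed.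

Step 4
Reactants: 7 (1R)-1-{3-[(tert-butyldiphenylsilyloxy)methyl]furan-2-yl}-3-methylbut-2-en-1-ol
Product: 8 tert-butyl[(2-{(1R)-3-methyl-1-[(triethylsilyl)oxy]but-2-en-1-yl}furan-3-yl)methoxy]diphenylsilane
Conditions: TESCl, imidazole, DMF, 0 °C
Reagents that add atoms: chlorotriethylsilane, CC[Si](Cl)(CC)CC
Why: Silylation under basic, non-ionising conditions leaves the acid-sensitive furfuryl allylic stereocentre untouched, blocks the ring expansion that a free furyl carbinol would undergo on oxidation, and puts on C3–O a group that can later be cleaved beside the TBDPS ether.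

Step 5
Reactants: 8 tert-butyl[(2-{(1R)-3-methyl-1-[(triethylsilyl)oxy]but-2-en-1-yl}furan-3-yl)methoxy]diphenylsilane
Product: 9 (2Z,5R)-3-[(tert-butyldiphenylsilyloxy)methyl]-7-methyl-4-oxo-5-[(triethylsilyl)oxy]octa-2,6-dienal
Conditions: NBS (1.05 equiv), NaHCO3, acetone–H2O (10:1), −20 °C, dark; cold extractive work-up, used at once
Reagents that add atoms: water, O
Why: Oxidative furan opening: NBS attacks the electron-rich furan at its free α-position (furan C5) faster than the isolated trisubstituted alkene, water adds at furan C2 and loss of HBr opens the ring to the cis-enedione, whose Z geometry is that of the former ring; the buffer and the absence of amines should keep the enal from isomerising.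

Step 6
Reactants: 9 (2Z,5R)-3-[(tert-butyldiphenylsilyloxy)methyl]-7-methyl-4-oxo-5-[(triethylsilyl)oxy]octa-2,6-dienal
Product: 10 (4R,5S,6R)-2-[(tert-butyldiphenylsilyloxy)methyl]-4-hydroxy-5-(prop-1-en-2-yl)-6-[(triethylsilyl)oxy]cyclohex-2-en-1-one
Conditions: Me2AlCl (2.2 equiv), CH2Cl2, −78 °C; H2O
Reagents that add atoms: none
Why: Me2AlCl binds the aldehyde oxygen, the aldehyde carbon C5 bonds to C4 while a methyl hydrogen of C8 passes to that oxygen through a six-centre array, the double bond moves to C8=CH2, and the alcohol–aluminium complex loses methane, so no protic acid is left to isomerise or ionise the product. The closest known reaction type is the Lewis-acid-promoted type 1 intramolecular carbonyl-ene cyclisation of 6,7-unsaturated aldehydes (citronellal to isopulegol, neral to isopiperitenol). The ring C5–C6–C1–C2–C3–C4 closes in a 6-exo-trig mode at the aldehyde carbon through a half-chair in which C6, C1 and C2 are already sp2. C4 is controlled by C3: allylic 1,3-strain keeps the C3–H bond in the plane of the C4=C8 alkene, so the tether and the OSiEt3 group lie on opposite faces and bonding on the tether face places OSiEt3 and the new isopropenyl group trans and both equatorial. C5 is controlled by the s-trans conformation of the Z enal, whose oxygen points away from the ketone, ends equatorial and trans to the isopropenyl group, and lies within reach of the C8 methyl. The step needs the Z geometry to last until ring closure and the aldehyde, not the ketone or the enone alkene, to be the enophile; the first is served by −78 °C and an aprotic Lewis acid, the second by the fact that only the aldehyde carbon can reach C4 through a six-membered array.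

Step 7
Reactants: 10 (4R,5S,6R)-2-[(tert-butyldiphenylsilyloxy)methyl]-4-hydroxy-5-(prop-1-en-2-yl)-6-[(triethylsilyl)oxy]cyclohex-2-en-1-one
Product: 11 (1S,5R,6S)-3-[(tert-butyldiphenylsilyloxy)methyl]-4-oxo-6-(prop-1-en-2-yl)-5-[(triethylsilyl)oxy]cyclohex-2-en-1-yl propanoate
Conditions: EtCO2H, PPh3, DIAD, toluene, 0 °C → rt
Reagents that add atoms: propanoic acid, CCC(=O)O
Why: Mitsunobu esterification activates the equatorial allylic C5 hydroxyl as a phosphonium leaving group and propanoate displaces it with inversion, turning the trans C4/C5 relationship into the cis one of the target; elimination is disfavoured because no C4–H bond is antiperiplanar to the equatorial leaving group, and an SN2′ path would have to attack the α-carbon of the enone.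

Step 8
Reactants: 11 (1S,5R,6S)-3-[(tert-butyldiphenylsilyloxy)methyl]-4-oxo-6-(prop-1-en-2-yl)-5-[(triethylsilyl)oxy]cyclohex-2-en-1-yl propanoate
Product: 12 (1S,5R,6S)-3-[(tert-butyldiphenylsilyloxy)methyl]-4-oxo-6-(propan-2-yl)-5-[(triethylsilyl)oxy]cyclohex-2-en-1-yl propanoate
Conditions: H2 (1 atm), RhCl(PPh3)3 (10 mol %), toluene–EtOH, rt
Reagents that add atoms: none
Why: Homogeneous hydrogenation with RhCl(PPh3)3 reduces the unhindered 1,1-disubstituted alkene and leaves the trisubstituted conjugated ring alkene, the allylic ester and the silyl ethers alone (the selectivity seen in carvone to carvotanacetone); no stereocentre is formed.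

Step 9
Reactants: 12 (1S,5R,6S)-3-[(tert-butyldiphenylsilyloxy)methyl]-4-oxo-6-(propan-2-yl)-5-[(triethylsilyl)oxy]cyclohex-2-en-1-yl propanoate
Product: 13 (1S,5R,6R)-3-[(tert-butyldiphenylsilyloxy)methyl]-5-hydroxy-4-oxo-6-(propan-2-yl)cyclohex-2-en-1-yl propanoate
Conditions: HF·pyridine, pyridine, THF, 0 °C
Reagents that add atoms: none
Why: Buffered fluoride cleaves a triethylsilyl ether far faster than a primary tert-butyldiphenylsilyl ether, so only the C3 hydroxyl should be freed, and the mildly acidic medium does not enolise the α-ketol or touch the propanoate (the descriptor at the isopropyl carbon changes only because the priorities change).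

Step 10
Reactants: 14 ethyl 2-(triphenylphosphoranylidene)propanoate, 15 (tert-butyldimethylsilyloxy)acetaldehyde
Product: 16 ethyl (2E)-4-(tert-butyldimethylsilyloxy)-2-methylbut-2-enoate
Conditions: CH2Cl2, rt
Reagents that add atoms: none
Why: Wittig olefination with a stabilised α-methyl ylide is under thermodynamic control of the betaine collapse and should give the E trisubstituted enoate.

Step 11
Reactants: 16 ethyl (2E)-4-(tert-butyldimethylsilyloxy)-2-methylbut-2-enoate
Product: 17 (2E)-4-(tert-butyldimethylsilyloxy)-2-methylbut-2-enoic acid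
Conditions: LiOH, THF–MeOH–H2O, rt; aq. HCl to pH 4, 0 °C
Reagents that add atoms: lithium hydroxide, [Li+].[OH-]
Why: Saponification of the ethyl ester; a primary TBS ether is stable to LiOH and to brief cold acidification, and the conjugated E alkene is not affected.

Step 12
Reactants: 13 (1S,5R,6R)-3-[(tert-butyldiphenylsilyloxy)methyl]-5-hydroxy-4-oxo-6-(propan-2-yl)cyclohex-2-en-1-yl propanoate, 17 (2E)-4-(tert-butyldimethylsilyloxy)-2-methylbut-2-enoic acid
Product: 18 (1R,5S,6S)-3-[(tert-butyldiphenylsilyloxy)methyl]-2-oxo-5-(propanoyloxy)-6-(propan-2-yl)cyclohex-3-en-1-yl (2E)-4-(tert-butyldimethylsilyloxy)-2-methylbut-2-enoate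
Conditions: DCC, DMAP (cat.), CH2Cl2, 0 °C → rt
Reagents that add atoms: none
Why: Steglich esterification acylates the only free hydroxyl under near-neutral conditions; the E enoate is the thermodynamically favoured isomer and should be kept, and the configuration at C3 is not involved in the bond formed.

Step 13
Reactants: 18 (1R,5S,6S)-3-[(tert-butyldiphenylsilyloxy)methyl]-2-oxo-5-(propanoyloxy)-6-(propan-2-yl)cyclohex-3-en-1-yl (2E)-4-(tert-butyldimethylsilyloxy)-2-methylbut-2-enoate
Product: 19 (1R,5S,6S)-3-(hydroxymethyl)-2-oxo-5-(propanoyloxy)-6-(propan-2-yl)cyclohex-3-en-1-yl (2E)-4-hydroxy-2-methylbut-2-enoate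
Conditions: HF·pyridine, THF, 0 °C → rt
Reagents that add atoms: none
Why: Fluoride-mediated cleavage of the two primary silyl ethers under mildly acidic, non-basic conditions should free both hydroxymethyl groups without hydrolysing or shifting either ester and without touching the enone.

Compound list
1 | 3-furanmethanol (furan-3-ylmethanol) | OCc1ccoc1 | starting material
2 | tert-butyl(furan-3-ylmethoxy)diphenylsilane | CC(C)(C)[Si](OCc1ccoc1)(c1ccccc1)c1ccccc1 | intermediate
3 | [(2-bromofuran-3-yl)methoxy](tert-butyl)diphenylsilane | CC(C)(C)[Si](OCc1ccoc1Br)(c1ccccc1)c1ccccc1 | intermediate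
4 | 3-methylbut-2-enal | CC(C)=CC=O | starting material
5 | {3-[(tert-butyldiphenylsilyloxy)methyl]furan-2-yl}lithium | [Li]c1occc1CO[Si](c1ccccc1)(c1ccccc1)C(C)(C)C | intermediate
6 | ethyl{3-[(tert-butyldiphenylsilyloxy)methyl]furan-2-yl}zinc | CC[Zn]c1occc1CO[Si](c1ccccc1)(c1ccccc1)C(C)(C)C | intermediate
7 | (1R)-1-{3-[(tert-butyldiphenylsilyloxy)methyl]furan-2-yl}-3-methylbut-2-en-1-ol | CC(C)=C[C@@H](O)c1occc1CO[Si](c1ccccc1)(c1ccccc1)C(C)(C)C | intermediate
8 | tert-butyl[(2-{(1R)-3-methyl-1-[(triethylsilyl)oxy]but-2-en-1-yl}furan-3-yl)methoxy]diphenylsilane | CC(C)=C[C@@H](O[Si](CC)(CC)CC)c1occc1CO[Si](c1ccccc1)(c1ccccc1)C(C)(C)C | intermediate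
9 | (2Z,5R)-3-[(tert-butyldiphenylsilyloxy)methyl]-7-methyl-4-oxo-5-[(triethylsilyl)oxy]octa-2,6-dienal | O=C/C=C(/CO[Si](c1ccccc1)(c1ccccc1)C(C)(C)C)C(=O)[C@H](O[Si](CC)(CC)CC)C=C(C)C | intermediate
10 | (4R,5S,6R)-2-[(tert-butyldiphenylsilyloxy)methyl]-4-hydroxy-5-(prop-1-en-2-yl)-6-[(triethylsilyl)oxy]cyclohex-2-en-1-one | O=C1C(CO[Si](c2ccccc2)(c2ccccc2)C(C)(C)C)=C[C@@H](O)[C@H](C(C)=C)[C@H]1O[Si](CC)(CC)CC | intermediate
11 | (1S,5R,6S)-3-[(tert-butyldiphenylsilyloxy)methyl]-4-oxo-6-(prop-1-en-2-yl)-5-[(triethylsilyl)oxy]cyclohex-2-en-1-yl propanoate | CCC(=O)O[C@H]1C=C(CO[Si](c2ccccc2)(c2ccccc2)C(C)(C)C)C(=O)[C@H](O[Si](CC)(CC)CC)[C@H]1C(C)=C | intermediate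
12 | (1S,5R,6S)-3-[(tert-butyldiphenylsilyloxy)methyl]-4-oxo-6-(propan-2-yl)-5-[(triethylsilyl)oxy]cyclohex-2-en-1-yl propanoate | CCC(=O)O[C@H]1C=C(CO[Si](c2ccccc2)(c2ccccc2)C(C)(C)C)C(=O)[C@H](O[Si](CC)(CC)CC)[C@H]1C(C)C | intermediate
13 | (1S,5R,6R)-3-[(tert-butyldiphenylsilyloxy)methyl]-5-hydroxy-4-oxo-6-(propan-2-yl)cyclohex-2-en-1-yl propanoate | CCC(=O)O[C@H]1C=C(CO[Si](c2ccccc2)(c2ccccc2)C(C)(C)C)C(=O)[C@H](O)[C@H]1C(C)C | intermediate
14 | ethyl 2-(triphenylphosphoranylidene)propanoate | CCOC(=O)C(C)=P(c1ccccc1)(c1ccccc1)c1ccccc1 | starting material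
15 | (tert-butyldimethylsilyloxy)acetaldehyde | CC(C)(C)[Si](C)(C)OCC=O | starting material
16 | ethyl (2E)-4-(tert-butyldimethylsilyloxy)-2-methylbut-2-enoate | CCOC(=O)/C(C)=C/CO[Si](C)(C)C(C)(C)C | intermediate
17 | (2E)-4-(tert-butyldimethylsilyloxy)-2-methylbut-2-enoic acid | OC(=O)/C(C)=C/CO[Si](C)(C)C(C)(C)C | intermediate
18 | (1R,5S,6S)-3-[(tert-butyldiphenylsilyloxy)methyl]-2-oxo-5-(propanoyloxy)-6-(propan-2-yl)cyclohex-3-en-1-yl (2E)-4-(tert-butyldimethylsilyloxy)-2-methylbut-2-enoate | CCC(=O)O[C@H]1C=C(CO[Si](c2ccccc2)(c2ccccc2)C(C)(C)C)C(=O)[C@H](OC(=O)/C(C)=C/CO[Si](C)(C)C(C)(C)C)[C@H]1C(C)C | intermediate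
19 | (1R,5S,6S)-3-(hydroxymethyl)-2-oxo-5-(propanoyloxy)-6-(propan-2-yl)cyclohex-3-en-1-yl (2E)-4-hydroxy-2-methylbut-2-enoate | CCC(=O)O[C@H]1C=C(CO)C(=O)[C@H](OC(=O)/C(C)=C/CO)[C@H]1C(C)C | target

Total step count: 13. Longest linear sequence: 11 steps (steps 1–9, 12 and 13, from 3-furanmethanol).

Steps most likely to fail

Step 6 (key step). The Z enal may isomerise to the E enal before it closes, and cationic character at C8 may divert the reaction to chloride capture or to proton loss towards a tetrasubstituted C4=C8 alkene. The fallback sets out from 9 and runs the closure as a chloride-terminated Prins cyclisation (SnCl4, CH2Cl2, −78 °C). The stronger Lewis acid should form the same C4–C5 bond through the same half-chair, and the C8 cation is trapped on purpose, to give the tertiary chloride (4R,5S,6R)-2-[(tert-butyldiphenylsilyloxy)methyl]-5-(2-chloropropan-2-yl)-4-hydroxy-6-[(triethylsilyl)oxy]cyclohex-2-en-1-one F1. Mitsunobu propionylation as in step 7 should give the inverted ester (1S,5R,6S)-3-[(tert-butyldiphenylsilyloxy)methyl]-6-(2-chloropropan-2-yl)-4-oxo-5-[(triethylsilyl)oxy]cyclohex-2-en-1-yl propanoate F2. Radical dechlorination (Bu3SnH, AIBN, toluene, 80 °C) then turns the chloride into the isopropyl group and comes back to the route at 12, so step 8 is no longer needed.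

Step 5. NBS may also attack the trisubstituted alkene (bromohydrin formation), and HBr or bromide may isomerise the Z enal or strip the triethylsilyl group during the reaction or work-up. The fallback sets out from 8 and uses dye-sensitised photo-oxygenation (O2, tetraphenylporphyrin, hν, CH2Cl2, −78 °C). Singlet oxygen adds across furan C2/C5 much faster than it ene-reacts with the alkene and should give the endoperoxide 6-[(tert-butyldiphenylsilyloxy)methyl]-1-{(1R)-3-methyl-1-[(triethylsilyl)oxy]but-2-en-1-yl}-2,3,7-trioxabicyclo[2.2.1]hept-5-ene F3. Reduction in the same flask with Me2S at −78 °C opens it under neutral, halide-free conditions and comes back to the route at 9.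

Step 3. Uncatalysed addition promoted by lithium salts may erode the facial selectivity, and the lithiofuran may suffer 1,4 O→C silyl migration or protonation before it reaches zinc. The fallback sets out from 3: bromine–lithium exchange and direct addition to 4 (n-BuLi, THF, −78 °C) gives the racemic alcohol 1-{3-[(tert-butyldiphenylsilyloxy)methyl]furan-2-yl}-3-methylbut-2-en-1-ol F4. MnO2 (CH2Cl2, rt) oxidises it to the ketone 1-{3-[(tert-butyldiphenylsilyloxy)methyl]furan-2-yl}-3-methylbut-2-en-1-one F5. CBS reduction ((S)-2-methyl-CBS-oxazaborolidine, catecholborane, toluene, −78 °C) comes back to the route at 7. The sense of induction assumes that the ortho-substituted furyl group acts as the larger flank; it is to be checked on the first run by Mosher ester analysis, and the mirror-image catalyst is used if it is reversed.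

Further compounds
F1 | step 6 | (4R,5S,6R)-2-[(tert-butyldiphenylsilyloxy)methyl]-5-(2-chloropropan-2-yl)-4-hydroxy-6-[(triethylsilyl)oxy]cyclohex-2-en-1-one | O=C1C(CO[Si](c2ccccc2)(c2ccccc2)C(C)(C)C)=C[C@@H](O)[C@H](C(C)(C)Cl)[C@H]1O[Si](CC)(CC)CC
F2 | step 6 | (1S,5R,6S)-3-[(tert-butyldiphenylsilyloxy)methyl]-6-(2-chloropropan-2-yl)-4-oxo-5-[(triethylsilyl)oxy]cyclohex-2-en-1-yl propanoate | CCC(=O)O[C@H]1C=C(CO[Si](c2ccccc2)(c2ccccc2)C(C)(C)C)C(=O)[C@H](O[Si](CC)(CC)CC)[C@H]1C(C)(C)Cl
F3 | step 5 | 6-[(tert-butyldiphenylsilyloxy)methyl]-1-{(1R)-3-methyl-1-[(triethylsilyl)oxy]but-2-en-1-yl}-2,3,7-trioxabicyclo[2.2.1]hept-5-ene (either bridgehead diastereomer) | CC(C)=C[C@@H](O[Si](CC)(CC)CC)C12OOC(O1)C=C2CO[Si](c1ccccc1)(c1ccccc1)C(C)(C)C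
F4 | step 3 | rac-1-{3-[(tert-butyldiphenylsilyloxy)methyl]furan-2-yl}-3-methylbut-2-en-1-ol | CC(C)=CC(O)c1occc1CO[Si](c1ccccc1)(c1ccccc1)C(C)(C)C
F5 | step 3 | 1-{3-[(tert-butyldiphenylsilyloxy)methyl]furan-2-yl}-3-methylbut-2-en-1-one | CC(C)=CC(=O)c1occc1CO[Si](c1ccccc1)(c1ccccc1)C(C)(C)C
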